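**Remarks and assumption.** Atom labels (O1, C2 … C8a, ring B primed) follow flavanone numbering and are used for all intermediates. The target SMILES corresponds to 2S at C2 and S at the side-chain carbinol. Assumption: the (S) antipode of the bisphosphine in step 12 is taken to deliver hydride to the face that gives 2S; if a test on a simple flavone shows the opposite sense, the (R) ligand is used and nothing else changes.

## Analysis of the target

The target is a flavanone: benzo ring A is fused to the dihydropyranone ring C, and C2 carries the 4-hydroxyphenyl ring B. Ring A is fully substituted: O1 on C8a, a 2,3-dihydroxy-3-methylbutyl chain on C8, hydroxyl on C7, prenyl on C6, hydroxyl on C5 and the C4 carbonyl on C4a. There are two stereocentres, C2 (S) and the side-chain carbinol (S). They are separated by five bonds and cannot control each other, so each must be set by a reagent or bought. The sensitive groups are the prenyl alkene (acid-induced chroman formation with a flanking phenol, electrophiles, hydrogenation), the diol with its tertiary alcohol (cyclodehydration onto O7), and C2, which epimerises under base through retro-oxa-Michael ring opening. The real difficulty is the pseudo-symmetry of the phloroglucinol core: O5 and O8a differ only in which carbon substituent is their neighbour, yet ring C must be closed on O8a alone. The strategy rests on the fact that C4 lies between C4a and C3 with O1 ortho to it on C8a. Ring C is therefore the sum of an ortho-iodophenol (iodine on C4a, free hydroxyl on C8a), carbon monoxide and a 4-oxygenated phenylacetylene.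

## Retrosynthetic reasoning

**23 to 22.** The three phenols and the diol are unmasked last. MOM ethers and an acetonide all fall in one acidic methanolysis. A flavanone tolerates this far better than base, which would open ring C and scramble C2.

**22 to 20.** C2 is set by adding hydride to C2 and a proton to C3 of flavone 20. The cut is placed here because the flavone is flat, robust and free of stereochemical liability during the harsh annulation. The forward step has to be a 1,4-reduction that is enantioselective under catalyst control, leaves the prenyl alkene alone, and holds the product as silyl enol ether 21 until work-up so that the ketone is not reduced and ring C does not open.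

**20 to 13, 17 and 16.** Three bonds are cut at once: C4a–C4, C4–C3 and O1–C2. Cutting at the carbonyl uses the only carbon of ring C that needs no substituent or stereochemistry, and lets it come from carbon monoxide 17 at the correct oxidation level. The remaining two carbons and ring B come from alkyne 16, and ring A arrives complete in iodophenol 13. The forward reaction has to carbonylate faster than it alkynylates directly and close the six-membered rather than the five-membered ring. The position of the iodine and the single free hydroxyl fix the regiochemistry.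

**16 to 15 to 14.** Alkyne 16 is the one-carbon homologue of aldehyde 15, which is the MOM ether of 14. The MOM ether keeps the ring B phenol out of the palladium chemistry and leaves with the others at the end.

**13 to 12 to 11.** The acetonide of 13 is taken back to diol 12, and the two methyl groups of the tertiary carbinol to the ester carbonyl of 11. This reduces the side chain to a three-carbon α-hydroxy ester whose stereocentre can be bought. Building the full five-carbon chain as a chiral epoxide would cost a separate asymmetric preparation, whereas 9 is commercial and the two methyl groups are added by a double Grignard addition.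

**11 to 8 and 9.** The C8–CH2 bond is cut to arylmagnesium 10 and the terminal carbon of 9. Intermediate 10 is generated from one of the two carbon–iodine bonds of 8 by halogen–metal exchange rather than by deprotonation. Exchange is site-defined and cannot touch the doubly activated allylic-benzylic CH2 of the prenyl group. It also avoids lithiating next to a bulky silyl ether, where shielding and O-to-C silyl migration would be expected. Opening 9 at its CH2 terminus does not involve the stereocentre.

**8 to 7.** Both carbon–iodine bonds go back to C–H. Phenol 7 has a mirror plane through C8a and C6, so its two ortho positions are identical, and double iodination has no regiochemical question to answer. One iodine later becomes the nucleophile for the side chain and the other is the handle for the carbonylation. The free hydroxyl is therefore by construction O8a, the oxygen remote from the prenyl group.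

**7 to 6 to 3 and 4.** The prenyl–C6 bond is made by directed lithiation between the two MOM ethers of 3, which gives aryllithium 5, and allylation with 4. The third oxygen carries a triisopropylsilyl group only for this step. As a poor, bulky director para to the reacting site it guarantees selectivity, and fluoride then removes it from 6.

**3 to 2 to 1.** The silyl/MOM pattern is put on phloroglucinol 1 by mono-silylation with the triol in excess to give 2, then exhaustive MOM protection.

## Alternatives that were turned down

**Alternative 1:** Ring A itself is taken apart at C7–C8 and C8a–C4a into cyclobutenone A2 and siloxyalkyne A3.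
- Forward step: heating A2 with A3 triggers a four-electron ring opening, [2+2] addition of the resulting ketene unit to the alkyne, a second four-electron opening and a six-electron closure, and gives the pentasubstituted phenol A1.
- For: A1 has all three oxygens distinguished (free O7, silyl on O8a, 4-methoxybenzyl on O5) and both carbon chains in place. Regiochemistry follows from connectivity and not from directing effects. On this point it is stronger than the chosen route, which relies on a symmetric intermediate and a mono-exchange.
- Against: neither A2 (prenyl on the sp3 carbon of a 3-alkoxycyclobutenone) nor A3 (an ynol silyl ether carrying the chiral acetonide) is a short preparation. After A1 ring C is still wholly missing: C4a functionalisation, exchange of protecting groups on three oxygens, annulation and C2 control all remain. The oxidative removal of the 4-methoxybenzyl group must also spare a very electron-rich ring and the prenyl group.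
- Comparison: the key step is spent on the ring that can be bought. The chosen route starts from phloroglucinol 1 and spends its key step on the ring that has to be made.

**Alternative 2:** Ring C is cut at C2–C3. The substrate is A5, a diazomethyl ketone on C4a with a 4-(methoxymethoxy)benzyl ether on O8a.
- Forward step: A5 is decomposed by dirhodium tetrakis(N-phthaloyl-tert-leucinate) A6, the divalent rhodium carboxylate Rh2(PTTL)4, whose enantiomer is chosen for the required 2S configuration. The carbenoid carbon C3 inserts into the benzylic ether C–H and gives flavanone A4.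
- For: ring closure and C2 are delivered together, at the right oxidation level, with no separate reduction. In stereochemical economy it beats the chosen route.
- Against: an acceptor-only carbenoid is unselective on this substrate. Six-membered insertion competes with attack on the O1 lone pair followed by a benzyl shift (which would close a five-membered ring instead), with attack on the carbonyl of the O5 acetate, with cyclopropanation of the prenyl alkene and with addition to the electron-rich ring. Enantiocontrol by catalyst A6 for unsubstituted diazoketones is modest. Making A5 also requires a carboxyl group on the hindered C4a position, its homologation to the diazoketone, and the same O8a differentiation that the chosen route solves.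
- Comparison: the chosen route pays one extra step for C2, but every bond-forming event in it is indifferent to the prenyl group.

**Alternative 3:** Ring C is cut at C3–C4 and O1–C2 at the flavan oxidation level.
- Forward step: salicylaldehyde A8, trimethyl orthoformate A9 and styrene A10 combine under a chiral Brønsted acid. Acetalisation of A8 by A9 in the flask and ionisation generate a cationic heterodiene of the ortho-quinone-methide type, which adds to A10 in an inverse-demand [4+2] reaction and gives the 2,4-cis-4-methoxyflavan A7.
- For: it is convergent, needs no pressure vessel, and sets C2 in the ring-forming step. A8 would come from the same arene as 13, with formylation in place of iodination. On these points it matches or beats the chosen route.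
- Against: the medium ionises acetals, and the substrate carries two MOM ethers, an acetonide and a prenyl group. The cation derived from A8 is strongly stabilised by its three ring oxygens, so it is sluggish towards the unactivated alkene of A10 and prone to an uncatalysed racemic pathway. A10 offers the chiral anion no binding handle. C4 arrives in A7 as a methyl ether, and its oxidation to the ketone costs further steps in which the C2–H (also benzylic and next to oxygen) and the prenyl group compete.
- Comparison: the chosen route takes C4 as a carbonyl directly from 17 and leaves the asymmetric step to a flat, robust flavone.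

Key step: step 11

## Route

**Step 1**
Reactants: 1 phloroglucinol (benzene-1,3,5-triol)
Product: 2 5-[(triisopropylsilyl)oxy]benzene-1,3-diol
Conditions: 1 (3 equiv), TIPSCl (1 equiv), imidazole, DMF, 0 °C to rt
Reagents that add atoms: triisopropylsilyl chloride, CC(C)[Si](Cl)(C(C)C)C(C)C
Why: Phenol silylation; the cheap triol in excess biases the statistics towards the mono-ether, and unreacted 1 is removed by aqueous extraction.

**Step 2**
Reactants: 2 5-[(triisopropylsilyl)oxy]benzene-1,3-diol
Product: 3 triisopropyl[3,5-bis(methoxymethoxy)phenoxy]silane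
Conditions: MOMCl (2.5 equiv), iPr2NEt, CH2Cl2, 0 °C to rt
Reagents that add atoms: chloromethyl methyl ether, COCCl
Why: O-alkylation of both free phenols under amine base; the aryl silyl ether is stable to these non-nucleophilic conditions.

**Step 3**
Reactants: 3 triisopropyl[3,5-bis(methoxymethoxy)phenoxy]silane; 4 prenyl bromide (1-bromo-3-methylbut-2-ene)
Product: 6 triisopropyl[3,5-bis(methoxymethoxy)-4-(3-methylbut-2-en-1-yl)phenoxy]silane, via aryllithium 5 (not isolated)
Conditions: n-BuLi, THF, 0 °C; CuI (10 mol%), 4, −78 °C to rt
Reagents that add atoms: none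
Why: Directed ortho-metalation occurs between the two MOM ethers, the doubly coordinated site para to the shielding silyl ether; copper-assisted allylation then attaches the prenyl group at its primary carbon.

**Step 4**
Reactants: 6 triisopropyl[3,5-bis(methoxymethoxy)-4-(3-methylbut-2-en-1-yl)phenoxy]silane
Product: 7 3,5-bis(methoxymethoxy)-4-(3-methylbut-2-en-1-yl)phenol
Conditions: TBAF, THF, 0 °C
Reagents that add atoms: none
Why: Fluoride cleavage of the aryl silyl ether; MOM ethers and the alkene are inert, and the phenol obtained is mirror-symmetric.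

**Step 5**
Reactants: 7 3,5-bis(methoxymethoxy)-4-(3-methylbut-2-en-1-yl)phenol
Product: 8 2,6-diiodo-3,5-bis(methoxymethoxy)-4-(3-methylbut-2-en-1-yl)phenol
Conditions: I2 (2.05 equiv), NaHCO3, THF–H2O, 0 °C, dark
Reagents that add atoms: iodine, II
Why: Electrophilic aromatic iodination of the phenoxide at both (identical) ortho positions, so only one product is possible. The phenoxide ring should be far more nucleophilic than the isolated alkene, which has no free hydroxyl next to it for iodoetherification.

**Step 6**
Reactants: 8 2,6-diiodo-3,5-bis(methoxymethoxy)-4-(3-methylbut-2-en-1-yl)phenol; 9 methyl (2S)-oxirane-2-carboxylate (methyl (S)-glycidate)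
Product: 11 methyl (2S)-2-hydroxy-3-[2-hydroxy-3-iodo-4,6-bis(methoxymethoxy)-5-(3-methylbut-2-en-1-yl)phenyl]propanoate, via arylmagnesium phenoxide 10 (not isolated)
Conditions: MeMgCl (1.0 equiv), LiCl, THF, −30 °C; iPrMgCl (1.1 equiv), −30 to 0 °C; CuI (10 mol%), 9, −40 to −20 °C; aq NH4Cl
Reagents that add atoms: none
Why: Iodine–magnesium exchange on the magnesium phenoxide should stop after one iodine, because a second exchange would place a third negative charge on the ring. Copper-catalysed SN2 opening of the glycidate at its CH2 terminus leaves the stereocentre untouched, so the S configuration of 9 is carried into 11. Any lactonisation onto the neighbouring phenol would be harmless, since the next step converts both carbonyl forms into the same tertiary alcohol.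

**Step 7**
Reactants: 11 methyl (2S)-2-hydroxy-3-[2-hydroxy-3-iodo-4,6-bis(methoxymethoxy)-5-(3-methylbut-2-en-1-yl)phenyl]propanoate
Product: 12 (2S)-1-[2-hydroxy-3-iodo-4,6-bis(methoxymethoxy)-5-(3-methylbut-2-en-1-yl)phenyl]-3-methylbutane-2,3-diol
Conditions: MeMgBr (6 equiv), THF, 0 °C to rt
Reagents that add atoms: methylmagnesium bromide, C[Mg]Br
Why: Double Grignard addition to the ester; the neighbouring magnesium alkoxide suppresses enolisation, so the carbinol centre is retained, and the aryl iodide does not exchange with a methyl Grignard reagent at this temperature.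

**Step 8**
Reactants: 12 (2S)-1-[2-hydroxy-3-iodo-4,6-bis(methoxymethoxy)-5-(3-methylbut-2-en-1-yl)phenyl]-3-methylbutane-2,3-diol
Product: 13 2-iodo-3,5-bis(methoxymethoxy)-4-(3-methylbut-2-en-1-yl)-6-{[(4S)-2,2,5,5-tetramethyl-1,3-dioxolan-4-yl]methyl}phenol
Conditions: 2,2-dimethoxypropane, PPTS (cat.), acetone, rt
Reagents that add atoms: 2,2-dimethoxypropane, COC(C)(C)OC
Why: Acid-catalysed transacetalisation closes the five-membered dioxolane on the 1,2-diol; the phenol stays free and aryl MOM ethers survive the pyridinium acid.

**Step 9**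
Reactants: 14 4-hydroxybenzaldehyde
Product: 15 4-(methoxymethoxy)benzaldehyde
Conditions: MOMCl, iPr2NEt, CH2Cl2, 0 °C to rt
Reagents that add atoms: chloromethyl methyl ether, COCCl
Why: Routine O-alkylation of an acidic phenol.

**Step 10**
Reactants: 15 4-(methoxymethoxy)benzaldehyde
Product: 16 1-ethynyl-4-(methoxymethoxy)benzene
Conditions: dimethyl (1-diazo-2-oxopropyl)phosphonate, K2CO3, MeOH, rt
Reagents that add atoms: dimethyl (1-diazo-2-oxopropyl)phosphonate, COP(=O)(OC)C(=[N+]=[N-])C(C)=O
Why: Seyferth–Gilbert homologation in the Ohira–Bestmann form: methanolysis frees the diazomethylphosphonate anion, which olefinates the aldehyde; loss of nitrogen and a 1,2-hydrogen shift give the terminal alkyne under conditions mild enough for the MOM ether.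

**Step 11**
Reactants: 13 2-iodo-3,5-bis(methoxymethoxy)-4-(3-methylbut-2-en-1-yl)-6-{[(4S)-2,2,5,5-tetramethyl-1,3-dioxolan-4-yl]methyl}phenol; 16 1-ethynyl-4-(methoxymethoxy)benzene; 17 carbon monoxide
Product: 20 5,7-bis(methoxymethoxy)-2-[4-(methoxymethoxy)phenyl]-6-(3-methylbut-2-en-1-yl)-8-{[(4S)-2,2,5,5-tetramethyl-1,3-dioxolan-4-yl]methyl}-4H-chromen-4-one, via hydroxyaryl ynone 18 (not isolated), via enaminone 19 (not isolated)
Conditions: PdCl2(PPh3)2 (5 mol%), CO (20 bar), 16 (1.5 equiv), Et2NH, 120 °C
Reagents that add atoms: none
Why: Zerovalent palladium, formed from PdCl2(PPh3)2 by the amine and CO, inserts into the C4a–I bond of 13; CO then inserts to give an aroylpalladium iodide, and amine-assisted transfer of the acetylide of 16 with reductive elimination forms C4a–C4 and C4–C3 in ynone 18. Diethylamine adds to the ynone in conjugate fashion to give enaminone 19, and the O8a hydroxyl closes ring C by 6-endo addition–elimination at C2, expelling the amine and forming O1–C2. The closest known reaction type is the palladium-catalysed carbonylative annulation of ortho-iodophenols with terminal arylacetylenes to flavones in a secondary amine. No stereocentre is formed, and the dioxolane centre is remote and untouched. Regiochemistry needs only that O8a is the one free oxygen flanking the iodine, which the symmetry-based synthesis of 13 guarantees, O5 being a MOM ether. Carbonylation must outrun direct alkynylation, which would end in five-membered ring closure; 20 bar of CO keeps the arylpalladium intermediate short-lived. Six-membered closure must beat 5-exo closure to the aurone, and passage through the enaminone secures it, because the amine-bearing carbon is then the only electrophilic site. MOM ethers, acetonide and prenyl group are inert to the basic medium.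

**Step 12**
Reactants: 20 5,7-bis(methoxymethoxy)-2-[4-(methoxymethoxy)phenyl]-6-(3-methylbut-2-en-1-yl)-8-{[(4S)-2,2,5,5-tetramethyl-1,3-dioxolan-4-yl]methyl}-4H-chromen-4-one
Product: 22 (2S)-5,7-bis(methoxymethoxy)-2-[4-(methoxymethoxy)phenyl]-6-(3-methylbut-2-en-1-yl)-8-{[(4S)-2,2,5,5-tetramethyl-1,3-dioxolan-4-yl]methyl}-2,3-dihydro-4H-chromen-4-one, via silyl enol ether 21 (not isolated)
Conditions: Cu(OAc)2 (5 mol%), (S)-DTBM-SEGPHOS (5.5 mol%), (EtO)2MeSiH (3 equiv), toluene, 0 °C to rt; then AcOH, THF–H2O, 0 °C
Reagents that add atoms: none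
Why: Enantioselective copper hydride conjugate reduction of a chromone-type enone: the bisphosphine-bound hydride adds to C2 from the face selected by the ligand and sets 2S under catalyst control, the side-chain centre being too remote to interfere. The copper enolate is silylated by the silane, which masks the ketone against 1,2-reduction and against ring opening until the mildly acidic hydrolysis protonates C3. The unactivated trisubstituted alkene is not a substrate for the catalyst.

**Step 13**
Reactants: 22 (2S)-5,7-bis(methoxymethoxy)-2-[4-(methoxymethoxy)phenyl]-6-(3-methylbut-2-en-1-yl)-8-{[(4S)-2,2,5,5-tetramethyl-1,3-dioxolan-4-yl]methyl}-2,3-dihydro-4H-chromen-4-one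
Product: 23 (2S)-8-[(2S)-2,3-dihydroxy-3-methylbutyl]-5,7-dihydroxy-2-(4-hydroxyphenyl)-6-(3-methylbut-2-en-1-yl)-2,3-dihydro-4H-chromen-4-one (target)
Conditions: HCl (1.25 M in MeOH), MeOH, 35 °C, stopped at full conversion
Reagents that add atoms: none
Why: Acid-catalysed acetal exchange with methanol removes the three MOM ethers and the acetonide together. Flavanones hold their C2 configuration in acid, unlike in base, and the mild temperature is chosen to stay below the threshold for cyclisation of the prenyl or diol chain onto the new phenols.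

## Compound list

1 | phloroglucinol (benzene-1,3,5-triol) | Oc1cc(O)cc(O)c1 | starting material
2 | 5-[(triisopropylsilyl)oxy]benzene-1,3-diol | CC(C)[Si](Oc1cc(O)cc(O)c1)(C(C)C)C(C)C | intermediate
3 | triisopropyl[3,5-bis(methoxymethoxy)phenoxy]silane | COCOc1cc(OCOC)cc(O[Si](C(C)C)(C(C)C)C(C)C)c1 | intermediate
4 | prenyl bromide (1-bromo-3-methylbut-2-ene) | CC(C)=CCBr | starting material
5 | [2,6-bis(methoxymethoxy)-4-(triisopropylsilyloxy)phenyl]lithium | [Li]c1c(OCOC)cc(O[Si](C(C)C)(C(C)C)C(C)C)cc1OCOC | intermediate
6 | triisopropyl[3,5-bis(methoxymethoxy)-4-(3-methylbut-2-en-1-yl)phenoxy]silane | CC(C)=CCc1c(OCOC)cc(O[Si](C(C)C)(C(C)C)C(C)C)cc1OCOC | intermediate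
7 | 3,5-bis(methoxymethoxy)-4-(3-methylbut-2-en-1-yl)phenol | CC(C)=CCc1c(OCOC)cc(O)cc1OCOC | intermediate
8 | 2,6-diiodo-3,5-bis(methoxymethoxy)-4-(3-methylbut-2-en-1-yl)phenol | CC(C)=CCc1c(OCOC)c(I)c(O)c(I)c1OCOC | intermediate
9 | methyl (2S)-oxirane-2-carboxylate | COC(=O)[C@@H]1CO1 | starting material
10 | chloromagnesium 2-(chloromagnesio)-6-iodo-3,5-bis(methoxymethoxy)-4-(3-methylbut-2-en-1-yl)phenoxide | CC(C)=CCc1c(OCOC)c(I)c(O[Mg]Cl)c([Mg]Cl)c1OCOC | intermediate
11 | methyl (2S)-2-hydroxy-3-[2-hydroxy-3-iodo-4,6-bis(methoxymethoxy)-5-(3-methylbut-2-en-1-yl)phenyl]propanoate | COC(=O)[C@@H](O)Cc1c(O)c(I)c(OCOC)c(CC=C(C)C)c1OCOC | intermediate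
12 | (2S)-1-[2-hydroxy-3-iodo-4,6-bis(methoxymethoxy)-5-(3-methylbut-2-en-1-yl)phenyl]-3-methylbutane-2,3-diol | CC(C)=CCc1c(OCOC)c(C[C@H](O)C(C)(C)O)c(O)c(I)c1OCOC | intermediate
13 | 2-iodo-3,5-bis(methoxymethoxy)-4-(3-methylbut-2-en-1-yl)-6-{[(4S)-2,2,5,5-tetramethyl-1,3-dioxolan-4-yl]methyl}phenol | CC(C)=CCc1c(OCOC)c(C[C@@H]2OC(C)(C)OC2(C)C)c(O)c(I)c1OCOC | intermediate
14 | 4-hydroxybenzaldehyde | O=Cc1ccc(O)cc1 | starting material
15 | 4-(methoxymethoxy)benzaldehyde | COCOc1ccc(C=O)cc1 | intermediate
16 | 1-ethynyl-4-(methoxymethoxy)benzene | C#Cc1ccc(OCOC)cc1 | intermediate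
17 | carbon monoxide | [C-]#[O+] | starting material
18 | 1-[2-hydroxy-4,6-bis(methoxymethoxy)-5-(3-methylbut-2-en-1-yl)-3-{[(4S)-2,2,5,5-tetramethyl-1,3-dioxolan-4-yl]methyl}phenyl]-3-[4-(methoxymethoxy)phenyl]prop-2-yn-1-one | CC(C)=CCc1c(OCOC)c(C[C@@H]2OC(C)(C)OC2(C)C)c(O)c(C(=O)C#Cc3ccc(OCOC)cc3)c1OCOC | intermediate
19 | 3-(diethylamino)-1-[2-hydroxy-4,6-bis(methoxymethoxy)-5-(3-methylbut-2-en-1-yl)-3-{[(4S)-2,2,5,5-tetramethyl-1,3-dioxolan-4-yl]methyl}phenyl]-3-[4-(methoxymethoxy)phenyl]prop-2-en-1-one | CC(C)=CCc1c(OCOC)c(C[C@@H]2OC(C)(C)OC2(C)C)c(O)c(C(=O)C=C(N(CC)CC)c3ccc(OCOC)cc3)c1OCOC | intermediate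
20 | 5,7-bis(methoxymethoxy)-2-[4-(methoxymethoxy)phenyl]-6-(3-methylbut-2-en-1-yl)-8-{[(4S)-2,2,5,5-tetramethyl-1,3-dioxolan-4-yl]methyl}-4H-chromen-4-one | CC(C)=CCc1c(OCOC)c(C[C@@H]3OC(C)(C)OC3(C)C)c2c(c1OCOC)C(=O)C=C(c1ccc(OCOC)cc1)O2 | intermediate
21 | (2S)-4-{[diethoxy(methyl)silyl]oxy}-5,7-bis(methoxymethoxy)-2-[4-(methoxymethoxy)phenyl]-6-(3-methylbut-2-en-1-yl)-8-{[(4S)-2,2,5,5-tetramethyl-1,3-dioxolan-4-yl]methyl}-2H-chromene | CC(C)=CCc1c(OCOC)c(C[C@@H]3OC(C)(C)OC3(C)C)c2c(c1OCOC)C(O[Si](C)(OCC)OCC)=C[C@@H](c1ccc(OCOC)cc1)O2 | intermediate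
22 | (2S)-5,7-bis(methoxymethoxy)-2-[4-(methoxymethoxy)phenyl]-6-(3-methylbut-2-en-1-yl)-8-{[(4S)-2,2,5,5-tetramethyl-1,3-dioxolan-4-yl]methyl}-2,3-dihydro-4H-chromen-4-one | CC(C)=CCc1c(OCOC)c(C[C@@H]3OC(C)(C)OC3(C)C)c2c(c1OCOC)C(=O)C[C@@H](c1ccc(OCOC)cc1)O2 | intermediate
23 | (2S)-8-[(2S)-2,3-dihydroxy-3-methylbutyl]-5,7-dihydroxy-2-(4-hydroxyphenyl)-6-(3-methylbut-2-en-1-yl)-2,3-dihydro-4H-chromen-4-one | CC(C)=CCc1c(O)c(C[C@H](O)C(C)(C)O)c2c(c1O)C(=O)C[C@@H](c1ccc(O)cc1)O2 | target

## Step count and risk

Total: 13 steps. Longest linear sequence: 11 steps (steps 1 to 8, then 11 to 13); steps 9 and 10 make the alkyne branch.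

**Step 11 (key step).** The likely failures are three.
- Direct alkynylation without uptake of CO, followed by five-membered ring closure, if CO insertion is slow at the doubly ortho-substituted, electron-rich arylpalladium.
- Aminocarbonylation, that is capture of the aroylpalladium by diethylamine in place of the acetylide.
- Sluggish oxidative addition at the hindered iodide.

Fallback: the ynone is built without CO. Alkyne 16 is deprotonated with n-BuLi and acylated with N-methoxy-N-methylcarbamoyl chloride to give N-methoxy-N-methyl-3-[4-(methoxymethoxy)phenyl]prop-2-ynamide F1. Iodophenol 13 is deprotonated with MeMgCl, magnesiated by iodine–magnesium exchange with iPrMgCl·LiCl, and acylated by F1. This gives ynone 18, now isolated. Warming 18 with diethylamine in ethanol closes ring C through 19, and the route is rejoined at 20.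

**Step 6.** The exchange may be slow or incomplete on an electron-rich magnesium phenoxide. The aryl-magnesium may be lost by protonation or by copper-mediated coupling with the 2-iodopropane formed in the exchange. Addition to the ester carbonyl may compete with epoxide opening.

Fallback: both ortho substituents are introduced by deprotonation of a neutral arene. This sets out from 7 and also bypasses step 5.
- Phenol 7 is converted with NaH and 2-(trimethylsilyl)ethoxymethyl chloride into {2-[3,5-bis(methoxymethoxy)-4-(3-methylbut-2-en-1-yl)phenoxymethoxy]ethyl}trimethylsilane F2.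
- Lithiation between the two acetal ethers (n-BuLi, THF, 0 °C), transmetalation with MgBr2·OEt2 and CuI-catalysed opening of 9 give methyl (2S)-2-hydroxy-3-[2,4-bis(methoxymethoxy)-3-(3-methylbut-2-en-1-yl)-6-{[2-(trimethylsilyl)ethoxy]methoxy}phenyl]propanoate F3.
- MeMgBr gives (2S)-1-[2,4-bis(methoxymethoxy)-3-(3-methylbut-2-en-1-yl)-6-{[2-(trimethylsilyl)ethoxy]methoxy}phenyl]-3-methylbutane-2,3-diol F4.
- 2,2-Dimethoxypropane and PPTS give the acetonide (2-{[3,5-bis(methoxymethoxy)-4-(3-methylbut-2-en-1-yl)-2-{[(4S)-2,2,5,5-tetramethyl-1,3-dioxolan-4-yl]methyl}phenoxy]methoxy}ethyl)trimethylsilane F5.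
- A second lithiation at the last ring position and an iodine quench at −78 °C give (2-{[2-iodo-3,5-bis(methoxymethoxy)-4-(3-methylbut-2-en-1-yl)-6-{[(4S)-2,2,5,5-tetramethyl-1,3-dioxolan-4-yl]methyl}phenoxy]methoxy}ethyl)trimethylsilane F6.
- TBAF in warm THF removes the silylethoxymethyl group from F6, and the route is rejoined at 13.

**Step 12.** The flavone is a hindered vinylogous ester flanked by the O5 MOM ether. Hydride transfer may therefore be slow, facial selectivity may be poor, and 1,2-reduction or ring opening of the copper enolate (which would erode the C2 configuration) may intervene.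

Fallback: catalyst control is given up in favour of separation and recycling. Flavone 20 is reduced with L-Selectride (LiBH(s-Bu)3) in THF at −78 °C to a mixture of 22 and its C2 epimer, (2R)-5,7-bis(methoxymethoxy)-2-[4-(methoxymethoxy)phenyl]-6-(3-methylbut-2-en-1-yl)-8-{[(4S)-2,2,5,5-tetramethyl-1,3-dioxolan-4-yl]methyl}-2,3-dihydro-4H-chromen-4-one F7. Because the side-chain centre is fixed, the two are diastereomers and are separated by preparative HPLC. F7 is recycled with a mild amine base, which opens ring C to the chalcone (E)-1-[2-hydroxy-4,6-bis(methoxymethoxy)-5-(3-methylbut-2-en-1-yl)-3-{[(4S)-2,2,5,5-tetramethyl-1,3-dioxolan-4-yl]methyl}phenyl]-3-[4-(methoxymethoxy)phenyl]prop-2-en-1-one F8; F8 recloses without selectivity, and the mixture is separated again. The route is rejoined at 22.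

## Further compounds

F1 | step 11 | N-methoxy-N-methyl-3-[4-(methoxymethoxy)phenyl]prop-2-ynamide | CON(C)C(=O)C#Cc1ccc(OCOC)cc1
F2 | step 6 | {2-[3,5-bis(methoxymethoxy)-4-(3-methylbut-2-en-1-yl)phenoxymethoxy]ethyl}trimethylsilane | CC(C)=CCc1c(OCOC)cc(OCOCC[Si](C)(C)C)cc1OCOC
F3 | step 6 | methyl (2S)-2-hydroxy-3-[2,4-bis(methoxymethoxy)-3-(3-methylbut-2-en-1-yl)-6-{[2-(trimethylsilyl)ethoxy]methoxy}phenyl]propanoate | COC(=O)[C@@H](O)Cc1c(OCOCC[Si](C)(C)C)cc(OCOC)c(CC=C(C)C)c1OCOC
F4 | step 6 | (2S)-1-[2,4-bis(methoxymethoxy)-3-(3-methylbut-2-en-1-yl)-6-{[2-(trimethylsilyl)ethoxy]methoxy}phenyl]-3-methylbutane-2,3-diol | CC(C)=CCc1c(OCOC)cc(OCOCC[Si](C)(C)C)c(C[C@H](O)C(C)(C)O)c1OCOC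
F5 | step 6 | (2-{[3,5-bis(methoxymethoxy)-4-(3-methylbut-2-en-1-yl)-2-{[(4S)-2,2,5,5-tetramethyl-1,3-dioxolan-4-yl]methyl}phenoxy]methoxy}ethyl)trimethylsilane | CC(C)=CCc1c(OCOC)cc(OCOCC[Si](C)(C)C)c(C[C@@H]2OC(C)(C)OC2(C)C)c1OCOC
F6 | step 6 | (2-{[2-iodo-3,5-bis(methoxymethoxy)-4-(3-methylbut-2-en-1-yl)-6-{[(4S)-2,2,5,5-tetramethyl-1,3-dioxolan-4-yl]methyl}phenoxy]methoxy}ethyl)trimethylsilane | CC(C)=CCc1c(OCOC)c(I)c(OCOCC[Si](C)(C)C)c(C[C@@H]2OC(C)(C)OC2(C)C)c1OCOC
F7 | step 12 | (2R)-5,7-bis(methoxymethoxy)-2-[4-(methoxymethoxy)phenyl]-6-(3-methylbut-2-en-1-yl)-8-{[(4S)-2,2,5,5-tetramethyl-1,3-dioxolan-4-yl]methyl}-2,3-dihydro-4H-chromen-4-one | CC(C)=CCc1c(OCOC)c(C[C@@H]3OC(C)(C)OC3(C)C)c2c(c1OCOC)C(=O)C[C@H](c1ccc(OCOC)cc1)O2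
F8 | step 12 | (E)-1-[2-hydroxy-4,6-bis(methoxymethoxy)-5-(3-methylbut-2-en-1-yl)-3-{[(4S)-2,2,5,5-tetramethyl-1,3-dioxolan-4-yl]methyl}phenyl]-3-[4-(methoxymethoxy)phenyl]prop-2-en-1-one | CC(C)=CCc1c(OCOC)c(C[C@@H]2OC(C)(C)OC2(C)C)c(O)c(C(=O)/C=C/c3ccc(OCOC)cc3)c1OCOC
A1 | alternative 1 | 3-[(4-methoxybenzyl)oxy]-2-(3-methylbut-2-en-1-yl)-6-{[(4S)-2,2,5,5-tetramethyl-1,3-dioxolan-4-yl]methyl}-5-[(triisopropylsilyl)oxy]phenol | CC(C)=CCc1c(O)c(C[C@@H]3OC(C)(C)OC3(C)C)c(O[Si](C(C)C)(C(C)C)C(C)C)cc1OCc1ccc(OC)cc1
A2 | alternative 1 | 3-[(4-methoxybenzyl)oxy]-4-(3-methylbut-2-en-1-yl)cyclobut-2-en-1-one | O=C1C=C(OCc2ccc(OC)cc2)C1CC=C(C)C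
A3 | alternative 1 | triisopropyl({3-[(4S)-2,2,5,5-tetramethyl-1,3-dioxolan-4-yl]prop-1-yn-1-yl}oxy)silane | CC(C)[Si](OC#CC[C@@H]1OC(C)(C)OC1(C)C)(C(C)C)C(C)C
A4 | alternative 2 | (2S)-2-[4-(methoxymethoxy)phenyl]-6-(3-methylbut-2-en-1-yl)-4-oxo-8-{[(4S)-2,2,5,5-tetramethyl-1,3-dioxolan-4-yl]methyl}-3,4-dihydro-2H-chromene-5,7-diyl diacetate | CC(C)=CCc1c(OC(C)=O)c(C[C@@H]3OC(C)(C)OC3(C)C)c2c(c1OC(C)=O)C(=O)C[C@@H](c1ccc(OCOC)cc1)O2
A5 | alternative 2 | 4-(diazoacetyl)-5-{[4-(methoxymethoxy)benzyl]oxy}-2-(3-methylbut-2-en-1-yl)-6-{[(4S)-2,2,5,5-tetramethyl-1,3-dioxolan-4-yl]methyl}-1,3-phenylene diacetate | CC(C)=CCc1c(OC(C)=O)c(C[C@@H]2OC(C)(C)OC2(C)C)c(OCc3ccc(OCOC)cc3)c(C(=O)C=[N+]=[N-])c1OC(C)=O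
A6 | alternative 2 | dirhodium tetrakis(N-phthaloyl-tert-leucinate) Rh2(PTTL)4 (hand of the catalyst not drawn) | [Rh+2].[Rh+2].CC(C)(C)C(N1C(=O)c2ccccc2C1=O)C([O-])=O.CC(C)(C)C(N1C(=O)c2ccccc2C1=O)C([O-])=O.CC(C)(C)C(N1C(=O)c2ccccc2C1=O)C([O-])=O.CC(C)(C)C(N1C(=O)c2ccccc2C1=O)C([O-])=O
A7 | alternative 3 | (2S,4S)-4-methoxy-5,7-bis(methoxymethoxy)-2-[4-(methoxymethoxy)phenyl]-6-(3-methylbut-2-en-1-yl)-8-{[(4S)-2,2,5,5-tetramethyl-1,3-dioxolan-4-yl]methyl}-3,4-dihydro-2H-chromene (2,4-cis) | CC(C)=CCc1c(OCOC)c(C[C@@H]3OC(C)(C)OC3(C)C)c2c(c1OCOC)[C@@H](OC)C[C@@H](c1ccc(OCOC)cc1)O2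
A8 | alternative 3 | 2-hydroxy-4,6-bis(methoxymethoxy)-5-(3-methylbut-2-en-1-yl)-3-{[(4S)-2,2,5,5-tetramethyl-1,3-dioxolan-4-yl]methyl}benzaldehyde | CC(C)=CCc1c(OCOC)c(C[C@@H]2OC(C)(C)OC2(C)C)c(O)c(C=O)c1OCOC
A9 | alternative 3 | trimethyl orthoformate | COC(OC)OC
A10 | alternative 3 | 1-ethenyl-4-(methoxymethoxy)benzene | C=Cc1ccc(OCOC)cc1
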